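**Retrosynthetic overview**
1. Target ⇒ tris-TBS ether; one buffered fluoride step at the end removes all protection.
2. C4–C5 bond ⇒ S-ethyl thioester of the chiral half plus a ring-B benzylzinc reagent (Fukuyama ketone synthesis).
3. C3–aryl bond (key step) ⇒ photochemical aryl-radical addition to the silyl ketene thioacetal of a D-malate. C2 is bought and C3 is set by 1,2-induction from C2.
4. The C1 ester / C4 thioester differentiation comes from regioselective methanolysis of D-malic anhydride.
5. No ring is formed. Both benzene rings are bought, and the prenyl group enters by ortho C-alkylation of 4-hydroxybenzaldehyde.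

Assumption: the SMILES is read as methyl (2R,3S), with OH and aryl anti on the C1–C5 zigzag. TBS = tert-butyldimethylsilyl, prenyl = 3-methylbut-2-enyl, PTH = 10-phenylphenothiazine.

**Step 1**
Reactants: 1 D-malic acid [(R)-2-hydroxybutanedioic acid]
Product: 3 (3R)-3-hydroxy-4-methoxy-4-oxobutanoic acid (1-methyl D-malate), via O-trifluoroacetylmalic anhydride 2 (not isolated)
Conditions: (CF3CO)2O, 0 °C → rt; evaporate; MeOH, rt
Reagents that add atoms: methanol, CO
Why: Dehydration gives the five-membered anhydride, and methanol opens it at the more electrophilic carbonyl next to the C–OCOCF3 carbon (regioselective anhydride alcoholysis) while also cleaving the labile trifluoroacetate; no bond to C2 is broken, so it stays R.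

**Step 2**
Reactants: 3 (3R)-3-hydroxy-4-methoxy-4-oxobutanoic acid
Product: 4 methyl (2R)-4-(ethylsulfanyl)-2-hydroxy-4-oxobutanoate
Conditions: EtSH, DCC, DMAP (cat.), CH2Cl2, 0 °C → rt
Reagents that add atoms: ethanethiol, CCS
Why: In this Steglich-type thioesterification the soft thiol outcompetes the secondary OH for the activated acid, and C2 is not touched.

**Step 3**
Reactants: 4 methyl (2R)-4-(ethylsulfanyl)-2-hydroxy-4-oxobutanoate; 5 tert-butyl(4-iodophenoxy)dimethylsilane
Product: 7 methyl (2R,3S)-2-(TBSO)-3-[4-(TBSO)phenyl]-4-(ethylsulfanyl)-4-oxobutanoate, via bis-silyl ketene thioacetal 6 (not isolated)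
Conditions: TBSOTf (2.3 equiv), Et3N (3 equiv), CH2Cl2, 0 °C; pentane, filter, concentrate; then 5 (1.5 equiv), PTH (5 mol %), 2,6-lutidine (1.2 equiv), degassed MeCN, 390 nm LED, 20 °C; chromatography removes the minor C3 epimer
Reagents that add atoms: tert-butyldimethylsilyl triflate, CC(C)(C)[Si](C)(C)OS(=O)(=O)C(F)(F)F
Why: Proposed new method: soft enolisation silylates the OH and converts only the more acidic thioester into ketene O-silyl S-ethyl acetal 6; excited PTH (E* about −2.1 V vs SCE) reduces iodide 5 to the aryl radical, which adds to the nucleophilic C3 terminus; the α-silyloxy-α-thio radical is oxidised by PTH radical cation (or by iodine formed from iodide) to a silyloxy thiocarbenium ion, and iodide/lutidine strip the silyl group to return the thioester, so the C3–aryl bond forms in a redox-neutral, base-free radical–polar crossover and the acidic new C3–H is never enolised; C3 is set by 1,2-induction from the bought C2 centre, because allylic 1,3-strain holds C2–H in the plane of the ketene acetal (for either alkene geometry) and the radical enters anti to the bulky OTBS group, the same anti sense as Fráter–Seebach alkylation of malates, giving (2R,3S); the closest known reaction types are photoredox α-arylation of enol silanes and enol acetates with diazonium or iodonium salts, photostimulated SRN1 arylation of enolates, and PTH-mediated aryl halide activation, none of them shown on a ketene thioacetal or with acyclic 1,2-stereocontrol.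

**Step 4**
Reactants: 8 4-hydroxybenzaldehyde; 9 prenyl bromide (1-bromo-3-methylbut-2-ene)
Product: 10 4-hydroxy-3-prenylbenzaldehyde
Conditions: KOH (1.1 equiv), H2O, rt, 24 h; acidify; chromatography
Reagents that add atoms: none
Why: This is direct ortho C-alkylation of an ambident phenoxide in water (oxygen hydrogen-bonded, para position blocked); the O-prenyl ether by-product is separated.

**Step 5**
Reactants: 10 4-hydroxy-3-prenylbenzaldehyde
Product: 12 [4-(TBSO)-3-prenylphenyl]methanol, via TBS-protected aldehyde 11 (not isolated)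
Conditions: TBSCl, imidazole, CH2Cl2, rt; then MeOH, NaBH4, 0 °C
Reagents that add atoms: tert-butyldimethylsilyl chloride, CC(C)(C)[Si](C)(C)Cl
Why: Phenol silylation is followed in the same flask by chemoselective borohydride reduction of the aldehyde; the trisubstituted alkene and the aryl silyl ether survive at 0 °C.

**Step 6**
Reactants: 12 [4-(TBSO)-3-prenylphenyl]methanol
Product: 14 tert-butyl[4-(chloromethyl)-2-prenylphenoxy]dimethylsilane, via benzylic mesylate 13 (not isolated)
Conditions: MsCl, Et3N, CH2Cl2, 0 °C → rt; short silica plug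
Reagents that add atoms: methanesulfonyl chloride, CS(=O)(=O)Cl
Why: The electron-rich benzylic alcohol is mesylated and the chloride released displaces the mesylate in situ (SN2), with no free acid present that could add to the prenyl group.

**Step 7**
Reactants: 7 methyl (2R,3S)-2-(TBSO)-3-[4-(TBSO)phenyl]-4-(ethylsulfanyl)-4-oxobutanoate; 14 tert-butyl[4-(chloromethyl)-2-prenylphenoxy]dimethylsilane
Product: 16 methyl (2R,3S)-2-(TBSO)-3-[4-(TBSO)phenyl]-5-[4-(TBSO)-3-prenylphenyl]-4-oxopentanoate, via benzylzinc chloride 15 (not isolated)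
Conditions: 14, Zn dust, LiCl, THF, rt; then 7, PdCl2(PPh3)2 (5 mol %), toluene–THF, rt
Reagents that add atoms: none
Why: LiCl-promoted zinc insertion gives a non-basic benzylzinc reagent, and Fukuyama ketone synthesis (Pd insertion into the C(O)–S bond, transmetalation, reductive elimination) stops at the ketone, spares the methyl ester, and does not enolise C3, so both centres are kept.

**Step 8**
Reactants: 16 methyl (2R,3S)-2-(TBSO)-3-[4-(TBSO)phenyl]-5-[4-(TBSO)-3-prenylphenyl]-4-oxopentanoate
Product: 17 methyl (2R,3S)-2-hydroxy-3-(4-hydroxyphenyl)-5-(4-hydroxy-3-prenylphenyl)-4-oxopentanoate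
Conditions: HF·pyridine, excess pyridine, THF, 0 °C → rt
Reagents that add atoms: none
Why: Fluoride cleaves all three Si–O bonds in a weakly acidic buffered medium, which avoids enolate chemistry (C3 epimerisation, retro-aldol, β-elimination) and is too mild for chroman formation from the prenylphenol.

**Compound list**
1 | D-malic acid, (R)-2-hydroxybutanedioic acid | OC(=O)[C@H](O)CC(=O)O | starting material
2 | (R)-2-(trifluoroacetoxy)succinic anhydride | O=C1[C@H](OC(=O)C(F)(F)F)CC(=O)O1 | intermediate
3 | (3R)-3-hydroxy-4-methoxy-4-oxobutanoic acid | COC(=O)[C@H](O)CC(=O)O | intermediate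
4 | methyl (2R)-4-(ethylsulfanyl)-2-hydroxy-4-oxobutanoate | COC(=O)[C@H](O)CC(=O)SCC | intermediate
5 | tert-butyl(4-iodophenoxy)dimethylsilane | CC(C)(C)[Si](C)(C)Oc1ccc(I)cc1 | starting material
6 | methyl (2R,3E)-2,4-bis(TBSO)-4-(ethylsulfanyl)but-3-enoate | COC(=O)[C@H](O[Si](C)(C)C(C)(C)C)/C=C(/SCC)O[Si](C)(C)C(C)(C)C | intermediate
7 | methyl (2R,3S)-2-(TBSO)-3-[4-(TBSO)phenyl]-4-(ethylsulfanyl)-4-oxobutanoate | COC(=O)[C@H](O[Si](C)(C)C(C)(C)C)[C@@H](C(=O)SCC)c1ccc(O[Si](C)(C)C(C)(C)C)cc1 | intermediate
8 | 4-hydroxybenzaldehyde | O=Cc1ccc(O)cc1 | starting material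
9 | prenyl bromide | CC(C)=CCBr | starting material
10 | 4-hydroxy-3-prenylbenzaldehyde | O=Cc1ccc(O)c(CC=C(C)C)c1 | intermediate
11 | 4-(TBSO)-3-prenylbenzaldehyde | O=Cc1ccc(O[Si](C)(C)C(C)(C)C)c(CC=C(C)C)c1 | intermediate
12 | [4-(TBSO)-3-prenylphenyl]methanol | OCc1ccc(O[Si](C)(C)C(C)(C)C)c(CC=C(C)C)c1 | intermediate
13 | 4-(TBSO)-3-prenylbenzyl methanesulfonate | CS(=O)(=O)OCc1ccc(O[Si](C)(C)C(C)(C)C)c(CC=C(C)C)c1 | intermediate
14 | tert-butyl[4-(chloromethyl)-2-prenylphenoxy]dimethylsilane | ClCc1ccc(O[Si](C)(C)C(C)(C)C)c(CC=C(C)C)c1 | intermediate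
15 | [4-(TBSO)-3-prenylbenzyl]zinc chloride | Cl[Zn]Cc1ccc(O[Si](C)(C)C(C)(C)C)c(CC=C(C)C)c1 | intermediate
16 | methyl (2R,3S)-2-(TBSO)-3-[4-(TBSO)phenyl]-5-[4-(TBSO)-3-prenylphenyl]-4-oxopentanoate | COC(=O)[C@H](O[Si](C)(C)C(C)(C)C)[C@@H](C(=O)Cc1ccc(O[Si](C)(C)C(C)(C)C)c(CC=C(C)C)c1)c1ccc(O[Si](C)(C)C(C)(C)C)cc1 | intermediate
17 | methyl (2R,3S)-2-hydroxy-3-(4-hydroxyphenyl)-5-(4-hydroxy-3-prenylphenyl)-4-oxopentanoate | COC(=O)[C@H](O)[C@@H](C(=O)Cc1ccc(O)c(CC=C(C)C)c1)c1ccc(O)cc1 | target

**Step count**
- Total steps: 8.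
- Longest linear sequence: 5 (steps 1, 2, 3, 7, 8). The ring-B branch (steps 4, 5, 6, 7, 8) is equally long.

**Steps most likely to fail**

**Step 3 (the proposed new arylation).**
- Risks: slow turnover with the electron-rich iodide, loss of the allylic OTBS group from 6 to give the fumarate-type thioester, and only modest facial selectivity.
- The fallback sets out from 5 and 6 and returns at 7. It replaces the light-driven radical addition with a two-electron copper aryl transfer.
- 5 is oxidised with mCPBA and TfOH in the presence of mesitylene to [4-(tert-butyldimethylsilyloxy)phenyl](2,4,6-trimethylphenyl)iodonium trifluoromethanesulfonate F1.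
- 6, now purified on Et3N-deactivated silica, is arylated in the dark with F1 and Cu(OTf)2 (10 mol %) in CH2Cl2 at rt. This Cu(I)/Cu(III) arylation of silyl ketene acetals by diaryliodonium salts is known to give tertiary α-aryl carbonyl centres without epimerisation, and it delivers 7.

**Step 7 (Fukuyama coupling of a hindered α-aryl thioester).**
- Risks: slow oxidative addition, decarbonylation of the acyl-palladium species, and bibenzyl formation.
- The fallback sets out from 7 and 15 and returns at 16. It builds the ketone by carbonyl addition and oxidation.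
- 7 is reduced with Et3SiH and Pd/C in CH2Cl2 to methyl (2R,3S)-2-(TBSO)-3-[4-(TBSO)phenyl]-4-oxobutanoate F2, which is used crude.
- Benzylzinc chloride 15 adds to it in THF at 0 °C to give methyl (2R,3R,4RS)-2-(TBSO)-3-[4-(TBSO)phenyl]-4-hydroxy-5-[4-(TBSO)-3-prenylphenyl]pentanoate F3 as a mixture of carbinol epimers.
- Dess–Martin periodinane buffered with NaHCO3 oxidises both epimers to 16.

**Step 4 (direct C-prenylation).**
- Risks: a yield of typically 40–50 %, with competing O- and bis-alkylation.
- The fallback sets out from 8 and returns at 11. It installs the prenyl group by cross-coupling.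
- 8 is brominated (Br2, CHCl3, 0 °C) to 3-bromo-4-hydroxybenzaldehyde F4.
- F4 is silylated (TBSCl, imidazole) to 3-bromo-4-(TBSO)benzaldehyde F5.
- F5 undergoes Stille coupling with tributyl(3-methylbut-2-enyl)stannane (Pd(PPh3)4, DMF, 90 °C) to give 11, which enters step 5 at the borohydride stage.

**Further compounds**
F1 | step 3 | [4-(tert-butyldimethylsilyloxy)phenyl](2,4,6-trimethylphenyl)iodonium trifluoromethanesulfonate | CC(C)(C)[Si](C)(C)Oc1ccc([I+]c2c(C)cc(C)cc2C)cc1.[O-]S(=O)(=O)C(F)(F)F
F2 | step 7 | methyl (2R,3S)-2-(TBSO)-3-[4-(TBSO)phenyl]-4-oxobutanoate | COC(=O)[C@H](O[Si](C)(C)C(C)(C)C)[C@@H](C=O)c1ccc(O[Si](C)(C)C(C)(C)C)cc1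
F3 | step 7 | methyl (2R,3R,4RS)-2-(TBSO)-3-[4-(TBSO)phenyl]-4-hydroxy-5-[4-(TBSO)-3-prenylphenyl]pentanoate | COC(=O)[C@H](O[Si](C)(C)C(C)(C)C)[C@@H](C(O)Cc1ccc(O[Si](C)(C)C(C)(C)C)c(CC=C(C)C)c1)c1ccc(O[Si](C)(C)C(C)(C)C)cc1
F4 | step 4 | 3-bromo-4-hydroxybenzaldehyde | O=Cc1ccc(O)c(Br)c1
F5 | step 4 | 3-bromo-4-(TBSO)benzaldehyde | O=Cc1ccc(O[Si](C)(C)C(C)(C)C)c(Br)c1
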